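**Strategy.** The route rests on disconnecting ring A, a hexasubstituted resorcinol monomethyl ether, into a cyclobutenone and a methyl ynol ether. The key step exploits the meta relationship of the hydroxyl at C3 and the methoxyl at C5 of ring A, which alternate with the 4-hydroxybenzyl groups at C2, C4 and C6, the ethano bridge to ring B sitting at C1. One thermal cascade forms the ring A bonds C3–C4, C5–C6 and C2–C3, closes ring A and delivers the phenol and the methyl ether already differentiated. Its precursor is a racemic 2,4-dibenzyl-3-(arylethyl)cyclobut-2-enone that already carries ring B. Every phenol travels as a benzyl ether, so the last step is a neutral hydrogenolysis.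

Key step: step 11

**Remarks on the chemistry.**
- Ring A locants used in the text: C1 carries the ethano bridge, C2, C4 and C6 the 4-hydroxybenzyl groups, C3 the hydroxyl and C5 the methoxyl. The systematic phenol names of the benzannulation product and of the target count from the hydroxyl carbon instead. Locants of the four-membered ring are always given as "cyclobutenone C2", "cyclobutenone C4" and so on.
- Benzyl ethers are the only protecting group. They survive the Grignard reagent, dilute acid and heat, and they come off without acid, so the finished electron-rich ring A with its three hydroxybenzyl groups never meets a protic acid or a formaldehyde-derived electrophile.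
- The target is achiral. Compounds with one stereocentre are racemic.
- In names, Bn′ = 4-(benzyloxy)benzyl and ArB = 5-(benzyloxy)-2-[4-(benzyloxy)benzyl]phenyl (protected ring B).

**Route**

Step 1
Reactants: 1 [4-(benzyloxy)phenyl]methanol
Product: 2 1-(benzyloxy)-4-(bromomethyl)benzene (Bn′Br)
Conditions: PBr3 (0.4 equiv), Et2O, 0 °C
Reagents that add atoms: phosphorus tribromide, BrP(Br)Br
Why: Standard bromination of an electron-rich benzylic alcohol through its phosphite ester and SN2 displacement; the aryl benzyl ether is inert.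

Step 2
Reactants: 3 ethoxyethyne (ethoxyacetylene); 2 1-(benzyloxy)-4-(bromomethyl)benzene
Product: 5 1-(benzyloxy)-4-(3-ethoxyprop-2-yn-1-yl)benzene, via lithium ethoxyacetylide 4 (not isolated)
Conditions: n-BuLi (1.0 equiv), THF, –78 °C; then 2 (0.9 equiv), DMPU, –78 → 0 °C; NH4Cl quench at 0 °C
Reagents that add atoms: none
Why: Deprotonation gives the alkoxyacetylide, and its SN2 alkylation with the reactive benzylic bromide in a dipolar cosolvent is the standard synthesis of 1-alkoxy-1-alkynes; the cold quench should prevent propargyl–allenyl isomerization.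

Step 3
Reactants: 5 1-(benzyloxy)-4-(3-ethoxyprop-2-yn-1-yl)benzene (two molecules)
Product: 7 rac-2,4-bis(Bn′)-3-ethoxycyclobut-2-en-1-one, via [4-(benzyloxy)benzyl]ketene 6 (not isolated)
Conditions: toluene (1 M), 110 °C, argon, open to a bubbler
Reagents that add atoms: none
Why: Retro-ene loss of ethylene from part of 5 gives ketene 6, which the remaining ynol ether captures in a (2+2) cycloaddition with its benzyl-bearing carbon bonding to the ketene carbonyl carbon, the established thermal self-condensation of 1-ethoxyalkynes to 2,4-disubstituted 3-ethoxycyclobutenones; the stereocentre at cyclobutenone C4 forms as a racemate and is lost later.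

Step 4
Reactants: 8 2-bromo-5-hydroxybenzaldehyde
Product: 9 5-(benzyloxy)-2-bromobenzaldehyde
Conditions: BnBr (1.1 equiv), K2CO3, DMF, rt
Reagents that add atoms: benzyl bromide, BrCc1ccccc1
Why: Williamson etherification of the phenoxide; aldehyde and aryl bromide are unaffected.

Step 5
Reactants: 9 5-(benzyloxy)-2-bromobenzaldehyde
Product: 10 4-(benzyloxy)-1-bromo-2-ethenylbenzene
Conditions: Ph3PCH3Br, KOt-Bu, THF, 0 °C → rt
Reagents that add atoms: methyltriphenylphosphonium bromide, C[P+](c1ccccc1)(c1ccccc1)c1ccccc1.[Br-]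
Why: Wittig methylenation supplies the second carbon of the ethano bridge and removes the aldehyde before any organozinc reagent is present.

Step 6
Reactants: 2 1-(benzyloxy)-4-(bromomethyl)benzene; 10 4-(benzyloxy)-1-bromo-2-ethenylbenzene
Product: 12 4-(benzyloxy)-1-(Bn′)-2-ethenylbenzene, via [4-(benzyloxy)benzyl]zinc bromide 11 (not isolated)
Conditions: 2 (1.3 equiv), Zn dust, LiCl, THF, 0 °C; then 10, Pd(OAc)2 (2 mol %), SPhos (4 mol %), THF, rt
Reagents that add atoms: none
Why: Zinc insertion into the benzylic C–Br bond followed by Negishi cross-coupling with the aryl bromide builds the ring B diarylmethane; the styrene and the benzyl ethers are spectators.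

Step 7
Reactants: 12 4-(benzyloxy)-1-(Bn′)-2-ethenylbenzene
Product: 14 2-(ArB)ethan-1-ol, via B-alkyl-9-BBN adduct 13 (not isolated)
Conditions: 9-BBN (1.3 equiv), THF, 0 °C → rt; then 3 M NaOH, 30% H2O2, 0 °C → rt
Reagents that add atoms: hydrogen peroxide, OO
Why: Hydroboration–oxidation; 9-BBN adds to the styrene with anti-Markovnikov selectivity and alkaline peroxide converts the C–B bond into the primary alcohol.

Step 8
Reactants: 14 2-(ArB)ethan-1-ol
Product: 15 4-(benzyloxy)-1-(Bn′)-2-(2-bromoethyl)benzene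
Conditions: CBr4, PPh3, CH2Cl2, 0 °C
Reagents that add atoms: carbon tetrabromide, BrC(Br)(Br)Br
Why: Appel bromination of a primary alcohol under neutral conditions by SN2 displacement of the alkoxyphosphonium group.

Step 9
Reactants: 15 4-(benzyloxy)-1-(Bn′)-2-(2-bromoethyl)benzene; 7 rac-2,4-bis(Bn′)-3-ethoxycyclobut-2-en-1-one
Product: 18 rac-2,4-bis(Bn′)-3-[2-(ArB)ethyl]cyclobut-2-en-1-one, via Grignard reagent 16 (not isolated), via cyclobutenol 17 (not isolated)
Conditions: 15 (1.3 equiv), Mg turnings, THF, 40 °C; anhydrous CeCl3, THF, –78 °C; then 7, –78 → 0 °C; then 1 M HCl, THF, 0 °C → rt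
Reagents that add atoms: water, O
Why: The CeCl3-modified Grignard reagent adds 1,2 to the vinylogous ester carbonyl with little α′-enolization, and dilute acid then ionizes the tertiary allylic alcohol, water adds at the ethoxy carbon and ethanol leaves, a Stork–Danheiser 1,3-carbonyl transposition as used to turn 3-ethoxycyclobutenones into 3-alkylcyclobutenones; a Grignard reagent is chosen over an alkyllithium because it does not deprotonate the diarylmethane CH2, and since cyclobutenone C2 and cyclobutenone C4 carry the same group any double-bond migration in 18 is degenerate.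

Step 10
Reactants: 19 trichloroethylene; 2 1-(benzyloxy)-4-(bromomethyl)benzene
Product: 23 1-(benzyloxy)-4-(3-methoxyprop-2-yn-1-yl)benzene, via dichlorovinyl methyl ether 20 (not isolated), via chloro(methoxy)ethyne 21 (not isolated), via lithium methoxyacetylide 22 (not isolated)
Conditions: KH (1.0 equiv), MeOH (1.0 equiv), THF, 0 °C; 19, –50 °C → rt; n-BuLi (2.1 equiv), –78 → –40 °C; then 2 (0.9 equiv), DMPU, –78 → 0 °C; NH4Cl quench at 0 °C
Reagents that add atoms: methanol, CO
Why: Methoxide converts trichloroethylene by elimination–addition into 20, n-BuLi then eliminates HCl to 21 and exchanges chlorine for lithium to give 22, and SN2 alkylation with the benzylic bromide gives the ynol ether, the known one-flask trichloroethylene route to alkoxyalkynes.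

Step 11
Reactants: 18 rac-2,4-bis(Bn′)-3-[2-(ArB)ethyl]cyclobut-2-en-1-one; 23 1-(benzyloxy)-4-(3-methoxyprop-2-yn-1-yl)benzene
Product: 28 3-methoxy-2,4,6-tris(Bn′)-5-[2-(ArB)ethyl]phenol, via vinylketene 24 (not isolated), via 4-vinylcyclobutenone 25 (not isolated), via dienylketene 26 (not isolated), via cyclohexadienone 27 (not isolated)
Conditions: 23 (1.5 equiv), toluene (0.5 M), argon, sealed tube, 80 °C then 110 °C
Reagents that add atoms: none
Why: Thermal 4π electrocyclic opening of 18 gives vinylketene 24 with the benzyl group of cyclobutenone C4 turned outward, and the polarized ynol ether 23 adds across the ketene C=C in a (2+2) cycloaddition to give 25, its benzyl-bearing nucleophilic carbon bonding to the ketene carbonyl carbon (ring A bond C3–C4) and its methoxy carbon to the other ketene carbon (ring A bond C5–C6). A second, reversible 4π opening gives dienylketene 26, which closes ring A as a six-membered carbocycle by 6π electrocyclization (ring A bond C2–C3) and tautomerizes from dienone 27 to the phenol. This is the Danheiser benzannulation of a cyclobutenone with an alkoxyalkyne, a known route to 3-alkoxyphenols. No stereocentre is created, and the single stereocentre of racemic 18 is erased in the first ring opening. The only selectivity needed is the orientation of the (2+2) step, which the donor oxygen of 23 secures by making the alkyne carbon remote from OMe the nucleophile, so that the two oxygens end up meta at C3 and C5 of ring A. The methyl ynol ether has no β-hydrogen and cannot fragment by a retro-ene path at these temperatures, the hindered phenol formed is a poor trap for ketene, and benzyl ethers and diarylmethanes are inert to heat in toluene.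

Step 12
Reactants: 28 3-methoxy-2,4,6-tris(Bn′)-5-[2-(ArB)ethyl]phenol
Product: 29 Bleochrin B, 3-methoxy-2,4,6-tris(4-hydroxybenzyl)-5-{2-[5-hydroxy-2-(4-hydroxybenzyl)phenyl]ethyl}phenol
Conditions: H2 (1 atm), 10% Pd/C, EtOAc/MeOH, rt
Reagents that add atoms: none
Why: Hydrogenolysis of the five aryl benzyl ethers over Pd/C is neutral and leaves the aryl methyl ether and the diarylmethane and bibenzyl C–C bonds untouched.

**Compound list**

1 | [4-(benzyloxy)phenyl]methanol | OCc1ccc(OCc2ccccc2)cc1 | starting material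
2 | 1-(benzyloxy)-4-(bromomethyl)benzene (Bn′Br) | BrCc1ccc(OCc2ccccc2)cc1 | intermediate
3 | ethoxyethyne (ethoxyacetylene) | CCOC#C | starting material
4 | lithium ethoxyacetylide | [Li]C#COCC | intermediate (not isolated)
5 | 1-(benzyloxy)-4-(3-ethoxyprop-2-yn-1-yl)benzene | CCOC#CCc1ccc(OCc2ccccc2)cc1 | intermediate
6 | [4-(benzyloxy)benzyl]ketene, 3-[4-(benzyloxy)phenyl]prop-1-en-1-one | O=C=CCc1ccc(OCc2ccccc2)cc1 | intermediate (not isolated)
7 | rac-2,4-bis[4-(benzyloxy)benzyl]-3-ethoxycyclobut-2-en-1-one | CCOC1=C(Cc2ccc(OCc3ccccc3)cc2)C(=O)C1Cc1ccc(OCc2ccccc2)cc1 | intermediate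
8 | 2-bromo-5-hydroxybenzaldehyde | O=Cc1cc(O)ccc1Br | starting material
9 | 5-(benzyloxy)-2-bromobenzaldehyde | O=Cc1cc(OCc2ccccc2)ccc1Br | intermediate
10 | 4-(benzyloxy)-1-bromo-2-ethenylbenzene | C=Cc1cc(OCc2ccccc2)ccc1Br | intermediate
11 | [4-(benzyloxy)benzyl]zinc bromide | Br[Zn]Cc1ccc(OCc2ccccc2)cc1 | intermediate (not isolated)
12 | 4-(benzyloxy)-1-[4-(benzyloxy)benzyl]-2-ethenylbenzene | C=Cc1cc(OCc2ccccc2)ccc1Cc1ccc(OCc2ccccc2)cc1 | intermediate
13 | 9-{2-[5-(benzyloxy)-2-[4-(benzyloxy)benzyl]phenyl]ethyl}-9-borabicyclo[3.3.1]nonane | C1CC2CCCC(C1)B2CCc1cc(OCc2ccccc2)ccc1Cc1ccc(OCc2ccccc2)cc1 | intermediate (not isolated)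
14 | 2-{5-(benzyloxy)-2-[4-(benzyloxy)benzyl]phenyl}ethan-1-ol | OCCc1cc(OCc2ccccc2)ccc1Cc1ccc(OCc2ccccc2)cc1 | intermediate
15 | 4-(benzyloxy)-1-[4-(benzyloxy)benzyl]-2-(2-bromoethyl)benzene | BrCCc1cc(OCc2ccccc2)ccc1Cc1ccc(OCc2ccccc2)cc1 | intermediate
16 | {2-[5-(benzyloxy)-2-[4-(benzyloxy)benzyl]phenyl]ethyl}magnesium bromide | Br[Mg]CCc1cc(OCc2ccccc2)ccc1Cc1ccc(OCc2ccccc2)cc1 | intermediate (not isolated)
17 | 2,4-bis[4-(benzyloxy)benzyl]-1-{2-[5-(benzyloxy)-2-[4-(benzyloxy)benzyl]phenyl]ethyl}-3-ethoxycyclobut-2-en-1-ol (racemic mixture of diastereomers) | CCOC1=C(Cc2ccc(OCc3ccccc3)cc2)C(O)(CCc2cc(OCc3ccccc3)ccc2Cc2ccc(OCc3ccccc3)cc2)C1Cc1ccc(OCc2ccccc2)cc1 | intermediate (not isolated)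
18 | rac-2,4-bis[4-(benzyloxy)benzyl]-3-{2-[5-(benzyloxy)-2-[4-(benzyloxy)benzyl]phenyl]ethyl}cyclobut-2-en-1-one | O=C1C(Cc2ccc(OCc3ccccc3)cc2)=C(CCc2cc(OCc3ccccc3)ccc2Cc2ccc(OCc3ccccc3)cc2)C1Cc1ccc(OCc2ccccc2)cc1 | intermediate (precursor of the key step)
19 | trichloroethylene | ClC=C(Cl)Cl | starting material
20 | (E)-1,2-dichloro-1-methoxyethene | CO/C(Cl)=C\Cl | intermediate (not isolated)
21 | chloro(methoxy)ethyne | COC#CCl | intermediate (not isolated)
22 | lithium methoxyacetylide | [Li]C#COC | intermediate (not isolated)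
23 | 1-(benzyloxy)-4-(3-methoxyprop-2-yn-1-yl)benzene | COC#CCc1ccc(OCc2ccccc2)cc1 | intermediate
24 | (3E)-2-[4-(benzyloxy)benzyl]-5-[4-(benzyloxy)phenyl]-3-[2-(ArB)ethyl]penta-1,3-dien-1-one (vinylketene) | O=C=C(Cc1ccc(OCc2ccccc2)cc1)/C(CCc1cc(OCc2ccccc2)ccc1Cc1ccc(OCc2ccccc2)cc1)=C/Cc1ccc(OCc2ccccc2)cc1 | intermediate (not isolated)
25 | rac-2,4-bis[4-(benzyloxy)benzyl]-3-methoxycyclobut-2-en-1-one carrying at cyclobutenone C4 the (E)-alkenyl group C(CH2CH2ArB)=CH–CH2C6H4OBn (4-vinylcyclobutenone) | O=C1C(Cc2ccc(OCc3ccccc3)cc2)=C(OC)C1(Cc1ccc(OCc2ccccc2)cc1)/C(CCc1cc(OCc2ccccc2)ccc1Cc1ccc(OCc2ccccc2)cc1)=C/Cc1ccc(OCc2ccccc2)cc1 | intermediate (not isolated)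
26 | 2,4-bis[4-(benzyloxy)benzyl]-7-[4-(benzyloxy)phenyl]-3-methoxy-5-[2-(ArB)ethyl]hepta-1,3,5-trien-1-one, ketene carbon and chain C5 cis across chain C3=C4, chain C5=C6 of E geometry (dienylketene) | O=C=C(Cc1ccc(OCc2ccccc2)cc1)/C(OC)=C(Cc1ccc(OCc2ccccc2)cc1)\C(CCc1cc(OCc2ccccc2)ccc1Cc1ccc(OCc2ccccc2)cc1)=C\Cc1ccc(OCc2ccccc2)cc1 | intermediate (not isolated)
27 | rac-2,4,6-tris[4-(benzyloxy)benzyl]-3-methoxy-5-[2-(ArB)ethyl]cyclohexa-2,4-dien-1-one | O=C1C(Cc2ccc(OCc3ccccc3)cc2)=C(OC)C(Cc2ccc(OCc3ccccc3)cc2)=C(CCc2cc(OCc3ccccc3)ccc2Cc2ccc(OCc3ccccc3)cc2)C1Cc1ccc(OCc2ccccc2)cc1 | intermediate (not isolated)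
28 | 3-methoxy-2,4,6-tris[4-(benzyloxy)benzyl]-5-{2-[5-(benzyloxy)-2-[4-(benzyloxy)benzyl]phenyl]ethyl}phenol | COc1c(Cc2ccc(OCc3ccccc3)cc2)c(O)c(Cc2ccc(OCc3ccccc3)cc2)c(CCc2cc(OCc3ccccc3)ccc2Cc2ccc(OCc3ccccc3)cc2)c1Cc1ccc(OCc2ccccc2)cc1 | intermediate (product of the key step)
29 | Bleochrin B | COc1c(Cc2ccc(O)cc2)c(O)c(Cc2ccc(O)cc2)c(CCc2cc(O)ccc2Cc2ccc(O)cc2)c1Cc1ccc(O)cc1 | target

**Totals**

Total step count: 12.
Longest linear sequence: 8 steps (steps 4, 5, 6, 7, 8, 9, 11 and 12, from 8 to 29).

**Steps most likely to fail**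

1. Step 11. The ynol ether may be consumed by self-reaction before it captures the vinylketene, or the cascade may stall before the second ring opening and the 6π closure because of crowding around the forming ring. The fallback sets out from cyclobutenone 18 and changes the alkyne partner and the order of oxygen functionalization. Commercial methyl [4-(benzyloxy)phenyl]acetate would be homologated by the Kowalski ester homologation (CH2Br2, lithium 2,2,6,6-tetramethylpiperidide, THF, –78 °C; n-BuLi; then TIPSCl) to the more robust silyl ynol ether triisopropyl({3-[4-(benzyloxy)phenyl]prop-1-yn-1-yl}oxy)silane F1. Benzannulation of F1 with 18 in toluene at 80–110 °C, a known siloxyalkyne variant, should give the 3-(triisopropylsiloxy)phenol F2. Methylation of its free hydroxyl (MeI, K2CO3, acetone, reflux) would give the methyl ether F3, and Bu4NF in THF would then free the other oxygen. Because the benzyl groups at C2 and C6 of ring A are identical, the two oxygen positions are interchangeable and this product is compound 28, where the route is rejoined.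

2. Step 9. The organometallic may deprotonate the α′-position of the vinylogous ester instead of adding to the carbonyl, or Wurtz coupling may erode the Grignard reagent. The fallback sets out from 7 and from alkylborane 13 (made from 12 as in step 7) and replaces the addition–transposition by a cross-coupling. Hydrolysis of 7 (2 M HCl, THF, rt) would give rac-2,4-bis[4-(benzyloxy)benzyl]-3-hydroxycyclobut-2-en-1-one F4. Tf2O and Et3N in CH2Cl2 at –78 °C would give the enol triflate rac-2,4-bis[4-(benzyloxy)benzyl]-3-(trifluoromethylsulfonyloxy)cyclobut-2-en-1-one F5. A B-alkyl Suzuki–Miyaura coupling of F5 with 13 (PdCl2(dppf), K3PO4, THF/DMF, rt) should give cyclobutenone 18 directly, where the route is rejoined; bromide 15 and the Grignard reagent are then not needed.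

3. Step 3. At the temperature that the retro-ene reaction needs, the ketene may dimerize, or the 3-ethoxycyclobutenone may open and react further. The fallback sets out from 5 and generates the same ketene at room temperature from another source. Commercial 3-[4-(benzyloxy)phenyl]propanoic acid would be converted with oxalyl chloride and catalytic DMF into 3-[4-(benzyloxy)phenyl]propanoyl chloride F6. Slow addition of F6 to 5 and Et3N in CH2Cl2 at rt dehydrochlorinates it to ketene 6, which the ynol ether 5 should trap by (2+2) cycloaddition to give 7, where the route is rejoined.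

**Further compounds**

F1 | step 11 | triisopropyl({3-[4-(benzyloxy)phenyl]prop-1-yn-1-yl}oxy)silane | CC(C)[Si](OC#CCc1ccc(OCc2ccccc2)cc1)(C(C)C)C(C)C
F2 | step 11 | 2,4,6-tris[4-(benzyloxy)benzyl]-5-{2-[5-(benzyloxy)-2-[4-(benzyloxy)benzyl]phenyl]ethyl}-3-(triisopropylsiloxy)phenol | CC(C)[Si](Oc1c(Cc2ccc(OCc3ccccc3)cc2)c(O)c(Cc2ccc(OCc3ccccc3)cc2)c(CCc2cc(OCc3ccccc3)ccc2Cc2ccc(OCc3ccccc3)cc2)c1Cc1ccc(OCc2ccccc2)cc1)(C(C)C)C(C)C
F3 | step 11 | triisopropylsilyl ether of 28 (methyl ether of F2) | CC(C)[Si](Oc1c(Cc2ccc(OCc3ccccc3)cc2)c(OC)c(Cc2ccc(OCc3ccccc3)cc2)c(CCc2cc(OCc3ccccc3)ccc2Cc2ccc(OCc3ccccc3)cc2)c1Cc1ccc(OCc2ccccc2)cc1)(C(C)C)C(C)C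
F4 | step 9 | rac-2,4-bis[4-(benzyloxy)benzyl]-3-hydroxycyclobut-2-en-1-one | O=C1C(Cc2ccc(OCc3ccccc3)cc2)=C(O)C1Cc1ccc(OCc2ccccc2)cc1
F5 | step 9 | rac-2,4-bis[4-(benzyloxy)benzyl]-3-(trifluoromethylsulfonyloxy)cyclobut-2-en-1-one | O=C1C(Cc2ccc(OCc3ccccc3)cc2)=C(OS(=O)(=O)C(F)(F)F)C1Cc1ccc(OCc2ccccc2)cc1
F6 | step 3 | 3-[4-(benzyloxy)phenyl]propanoyl chloride | O=C(Cl)CCc1ccc(OCc2ccccc2)cc1
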